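The runs are simulated for substances that don't exist; noise was put on by code.

The ratio I start from is 2.00, partner to starting material. It is the same in the north-west run as in the south-west run, whose charges are both multiplied by 2.00. So I ask of the north-west run how much faster it walks the south-west curve.

| setting | south-west | east | south-east | north-west |
|---|---|---|---|---|
| starting material | 250 mM | 380 mM | 250 mM | 500 mM |
| partner | 500 mM | 500 mM | 250 mM | 1000 mM |
| time |  |  |  | 32 min |

| run | time / min | [product] / mM |
|---|---|---|
| south-west run | 1.1 | 7.6 |
| south-west run | 3.5 | 20.9 |
| south-west run | 6.7 | 39.2 |
| south-west run | 11 | 59.6 |
| south-west run | 15 | 76.9 |
| south-west run | 20 | 94.9 |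
| south-west run | 26 | 116.2 |
| south-west run | 32 | 135.6 |
| east run | 1.1 | 9.0 |
| east run | 3.5 | 27.6 |
| east run | 6.7 | 50.6 |
| east run | 11 | 75.4 |
| east run | 15 | 98.5 |
| east run | 20 | 124.6 |
| east run | 26 | 154.1 |
| east run | 32 | 178.9 |
| south-east run | 1.1 | 3.5 |
| south-east run | 3.5 | 14.1 |
| south-east run | 6.7 | 23.9 |
| south-east run | 11 | 38.2 |
| south-east run | 15 | 49.6 |
| south-east run | 20 | 62.6 |
| south-east run | 26 | 78.5 |
| south-east run | 32 | 92.0 |

(readings scatter by 1 mM)

- Overall: starting material + partner -> product.
- Constant volume, constant temperature.
- Readings of a species count what is bound in complexes too.
- "The second partner" is partner.
- An order is taken over about fifteen percent of the charge, up and down.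

- order of the initial rate in [starting material], near the charge of the south-west run, the rate being that where two percent of its starting material are product (one fixed amount of product, the same in the runs compared)
- order of the initial rate in [partner], near the charge of the south-west run, the rate being that where two percent of its starting material are product
- product in the north-west run at 32 min, as a share of the starting material charged

I lay the rates out as a ladder, fastest first. Over the first 11 min the east run makes 6.85 mM min⁻¹, the south-west run 5.42 mM min⁻¹ and the south-east run 3.47 mM min⁻¹. The south-west run has then turned 23.8 % of its starting material, the limiting reagent there, so the charges still roughly stand. East against south-west reads an apparent order of 0.562 in starting material, and south-west against south-east reads 0.642 in partner. A rung further down, the south-west run has slowed by its last interval to 3.23 mM min⁻¹, with about 114 mM of its starting material left.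

Now the rule. A fixed share of more starting material is more product, while the rate grows by less than the charge. So, for a rate that follows a power law and with the charge of partner held, the time to that share stretches roughly with the charge of starting material, with an exponent of one minus the order, which I call the stretch exponent: 0.438. With the charge of starting material held, partner shortens the time with exponent 0.642. With the ratio of the charges held, the north-west clock therefore runs faster by 1.15, and its 32 min equal 36.8 min of the south-west run, past the last reading.

In a first round I extend the south-west curve at its last slope and reach 151 mM. I put that answer back in: the mean rate of the extension belongs to the amounts left halfway there, so the power law lowers the slope to 2.88 mM min⁻¹. That gives 150 mM, a share of 59.8 %.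

The forecast gives orders of 0.62 in starting material and 0.62 in partner and a share of 59 %, a little below mine, and it starts from the same place: “North-west keeps the south-west ratio”.

The north-west run gives 62.5 % at 32 min, more than my 59.8 %, and the steps behind it are these:

    starting material + partner → product (0.3318 M⁻¹ min⁻¹)
    starting material + 2 partner → product + partner (0.3918 M⁻² min⁻¹)
    2 starting material ⇌ idle substrate dimer, settled at all times (5.550 M⁻¹)
    2 partner ⇌ idle reagent dimer, settled at all times (9.350 M⁻¹)

The orders near the south-west charge are 0.66 in starting material and 0.67 in partner, which puts the stretch exponent at 0.340 against my 0.438, and, carried over the doubling, the north-west clock at 1.26 against my 1.15. On the east run, with the same charge of partner and a starting-material ratio of 1.52, my exponent gives a stretch of 1.20 for a quarter of its own starting material. That run takes 14.2 min against 11.9 min in the south-west run, a ratio of 1.19.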